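**Strategy.** Ring atoms: C1 (ketone), C2 (amide-bearing), C3, C4 (carbinol), C5 and C6 (oxirane). Everything rests on closing the cyclohexenone ring at C1–C6. The key step exploits the 1,4-relation of the C4 oxygen and the C1 carbonyl across the cis C2=C3 bond: the precursor ties them as an α-amido butenolide whose C4 also carries a (Z)-2-iodovinyl arm (C5=C6) and a vinyl group. Iodine–lithium exchange makes C6 attack the lactone carbonyl C1; the oxygen bridge opens, so the furanone is traded for the cyclohexadienone, and the freed C4 lithium alkoxide then steers t-BuOOLi to close the C5–C6 oxirane syn to it in the same flask. A Heck coupling finishes the trienamide.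

Key step: step 15

Remark: the aminocyclopentenone unit is written as the enol tautomer shown in the target; the labels C1–C6 are kept for the corresponding atoms of all intermediates.

**Part A – phosphonoglycinate carrying the upper side chain**

Step 1
Reactants: 1 cyclohexanecarbaldehyde; 2 ethyl (2E)-4-(diethoxyphosphoryl)but-2-enoate
Product: 3 ethyl (2E,4E)-5-cyclohexylpenta-2,4-dienoate
Conditions: LiN(SiMe3)2, THF, −78 to 0 °C
Reagents that add atoms: none
Why: Vinylogous Horner–Wadsworth–Emmons olefination of the aldehyde with the lithiated phosphonocrotonate should give the (2E,4E)-dienoate, because the stabilised phosphonate adduct eliminates under thermodynamic control.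

Step 2
Reactants: 3 ethyl (2E,4E)-5-cyclohexylpenta-2,4-dienoate
Product: 4 (2E,4E)-5-cyclohexylpenta-2,4-dienoic acid
Conditions: LiOH, THF/MeOH/H2O, 25 °C; then aq HCl
Reagents that add atoms: lithium hydroxide, [Li+].[OH-]
Why: Saponification of the ethyl ester leaves the conjugated diene geometry untouched.

Step 3
Reactants: 5 methyl 2-{[(benzyloxy)carbonyl]amino}-2-(dimethoxyphosphoryl)acetate (racemic)
Product: 6 methyl 2-amino-2-(dimethoxyphosphoryl)acetate (racemic, used at once)
Conditions: H2 (1 atm), Pd/C, MeOH, 25 °C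
Reagents that add atoms: none
Why: Hydrogenolysis of the benzyl carbamate frees the α-amino phosphonate.

Step 4
Reactants: 4 (2E,4E)-5-cyclohexylpenta-2,4-dienoic acid; 6 methyl 2-amino-2-(dimethoxyphosphoryl)acetate
Product: 7 methyl 2-[(2E,4E)-5-cyclohexylpenta-2,4-dienamido]-2-(dimethoxyphosphoryl)acetate (racemic)
Conditions: DCC, HOBt (cat.), CH2Cl2, 0 to 25 °C
Reagents that add atoms: none
Why: Carbodiimide amide coupling acylates the free amine and gives the N-acyl phosphonoglycinate needed for dehydroamino acid synthesis.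

**Part B – core**

Step 5
Reactants: 8 4-{[tert-butyl(dimethyl)silyl]oxy}but-2-yn-1-ol
Product: 9 (2Z)-4-{[tert-butyl(dimethyl)silyl]oxy}-3-iodobut-2-en-1-ol
Conditions: NaAlH2(OCH2CH2OMe)2, THF, 0 °C; then I2, −78 °C
Reagents that add atoms: iodine, II
Why: Hydroxyl-directed trans-hydroalumination of the propargylic alcohol (hydride to the proximal, aluminium to the distal alkyne carbon) and iodinolysis with retention should give the (Z)-3-iodoallylic alcohol, fixing the alkene geometry that later defines C4.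

Step 6
Reactants: 9 (2Z)-4-{[tert-butyl(dimethyl)silyl]oxy}-3-iodobut-2-en-1-ol; 10 ethynyl(trimethyl)silane
Product: 11 (2E)-3-({[tert-butyl(dimethyl)silyl]oxy}methyl)-5-(trimethylsilyl)pent-2-en-4-yn-1-ol
Conditions: PdCl2(PPh3)2 (cat.), CuI (cat.), Et3N, THF, 25 °C
Reagents that add atoms: none
Why: Sonogashira coupling of the alkenyl iodide proceeds with retention of alkene geometry and brings in the two carbons that become C5 and C6.

Step 7
Reactants: 11 (2E)-3-({[tert-butyl(dimethyl)silyl]oxy}methyl)-5-(trimethylsilyl)pent-2-en-4-yn-1-ol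
Product: 12 (2E)-3-({[tert-butyl(dimethyl)silyl]oxy}methyl)-5-iodopent-2-en-4-yn-1-ol
Conditions: N-iodosuccinimide, AgNO3 (cat.), DMF, 25 °C, dark
Reagents that add atoms: N-iodosuccinimide, O=C1CCC(=O)N1I
Why: Silver-catalysed iododesilylation (electrophilic ipso-substitution at the alkynylsilane) should give the 1-iodoalkyne directly under neutral conditions.

Step 8
Reactants: 12 (2E)-3-({[tert-butyl(dimethyl)silyl]oxy}methyl)-5-iodopent-2-en-4-yn-1-ol
Product: 13 (2E,4Z)-3-({[tert-butyl(dimethyl)silyl]oxy}methyl)-5-iodopenta-2,4-dien-1-ol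
Conditions: 2-nitrobenzenesulfonohydrazide, Et3N, THF/i-PrOH, 25 °C
Reagents that add atoms: none
Why: Diimide generated in the flask adds hydrogen syn to the iodoalkyne much faster than to the trisubstituted alkene, so the (Z)-alkenyl iodide should result (diimide cis-reduction).

Step 9
Reactants: 13 (2E,4Z)-3-({[tert-butyl(dimethyl)silyl]oxy}methyl)-5-iodopenta-2,4-dien-1-ol
Product: 14 [(2S,3S)-3-({[tert-butyl(dimethyl)silyl]oxy}methyl)-3-[(Z)-2-iodoethenyl]oxiran-2-yl]methanol
Conditions: Ti(Oi-Pr)4 (cat.), L-(+)-diethyl tartrate (cat.), t-BuOOH, 4 Å molecular sieves, CH2Cl2, −20 °C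
Reagents that add atoms: tert-butyl hydroperoxide, CC(C)(C)OO
Why: Sharpless asymmetric epoxidation of the trisubstituted allylic alcohol with the catalyst from Ti(Oi-Pr)4 and L-(+)-diethyl tartrate should deliver oxygen to the face that gives the (2S,3S)-epoxy alcohol, which sets the quaternary carbon (later C4) together with its oxygen, while the distal iodoalkene, not being part of an allylic alcohol, stays untouched.

Step 10
Reactants: 14 [(2S,3S)-3-({[tert-butyl(dimethyl)silyl]oxy}methyl)-3-[(Z)-2-iodoethenyl]oxiran-2-yl]methanol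
Product: 15 tert-butyl{[(2S,3R)-3-(iodomethyl)-2-[(Z)-2-iodoethenyl]oxiran-2-yl]methoxy}dimethylsilane
Conditions: I2, PPh3, imidazole, CH2Cl2, 0 °C
Reagents that add atoms: iodine, II
Why: Appel-type iodination of the primary alcohol leaves the oxirane and both stereocentres intact (the descriptor at the CH carbon changes only through priority).

Step 11
Reactants: 15 tert-butyl{[(2S,3R)-3-(iodomethyl)-2-[(Z)-2-iodoethenyl]oxiran-2-yl]methoxy}dimethylsilane
Product: 16 (1Z,3S)-3-({[tert-butyl(dimethyl)silyl]oxy}methyl)-1-iodopenta-1,4-dien-3-ol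
Conditions: Zn dust, EtOH, 60 °C
Reagents that add atoms: none
Why: Zinc inserts into the primary C–I bond and β-elimination opens the oxirane (reductive opening of an epoxy iodide), which unveils the vinyl group and the tertiary alcohol without touching the C4–O bond, so the configuration is retained.

Step 12
Reactants: 16 (1Z,3S)-3-({[tert-butyl(dimethyl)silyl]oxy}methyl)-1-iodopenta-1,4-dien-3-ol
Product: 17 (2S,3Z)-2-ethenyl-4-iodobut-3-ene-1,2-diol
Conditions: Bu4NF, THF, 0 °C
Reagents that add atoms: none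
Why: Fluoride cleaves the primary silyl ether under non-acidic conditions that spare the tertiary bis-allylic alcohol.

Step 13
Reactants: 17 (2S,3Z)-2-ethenyl-4-iodobut-3-ene-1,2-diol
Product: 18 (2S,3Z)-2-ethenyl-2-hydroxy-4-iodobut-3-enal (used crude)
Conditions: SO3·pyridine, DMSO, i-Pr2NEt, CH2Cl2, 0 °C
Reagents that add atoms: none
Why: Parikh–Doering oxidation converts only the primary alcohol of the 1,2-diol into the aldehyde and cannot touch the tertiary one.

Step 14
Reactants: 18 (2S,3Z)-2-ethenyl-2-hydroxy-4-iodobut-3-enal; 7 methyl 2-[(2E,4E)-5-cyclohexylpenta-2,4-dienamido]-2-(dimethoxyphosphoryl)acetate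
Product: 20 (2E,4E)-5-cyclohexyl-N-{(5R)-5-ethenyl-5-[(Z)-2-iodoethenyl]-2-oxo-2,5-dihydrofuran-3-yl}penta-2,4-dienamide, via hydroxy dehydroamino ester 19 (not isolated)
Conditions: DBU, LiCl, MeCN, −20 to 25 °C
Reagents that add atoms: none
Why: Horner–Wadsworth–Emmons olefination followed by lactonisation: only the dehydroamino ester with the C4 oxygen cis to the ester can lactonise, and DBU should equilibrate the other isomer through its N-deprotonated 1-azaallyl form, so the mixture drains into the butenolide, which locks the cis C2=C3 geometry and keeps C4 unchanged.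

Step 15
Reactants: 20 (2E,4E)-5-cyclohexyl-N-{(5R)-5-ethenyl-5-[(Z)-2-iodoethenyl]-2-oxo-2,5-dihydrofuran-3-yl}penta-2,4-dienamide
Product: 24 (2E,4E)-5-cyclohexyl-N-[(1R,5R,6S)-5-ethenyl-5-hydroxy-2-oxo-7-oxabicyclo[4.1.0]hept-3-en-3-yl]penta-2,4-dienamide, via alkenyllithium amidate 21 (not isolated), via oxygen-bridged adduct 22 (not isolated), via dilithium p-quinolate 23 (not isolated)
Conditions: LiN(SiMe3)2 (1 equiv), THF, −78 °C; t-BuLi (2 equiv), −100 to −78 °C; then t-BuOOH (decane), −78 to −20 °C; aq NH4Cl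
Reagents that add atoms: tert-butyl hydroperoxide, CC(C)(C)OO
Why: Deprotonation of the amide N–H and iodine–lithium exchange with retention give the (Z)-alkenyllithium 21, whose C6 attacks the lactone carbonyl C1 on the face where the C4 stereocentre holds the arm, and the oxygen-bridged adduct 22 collapses by C1–O cleavage to the dilithium p-quinolate 23, so the ring oxygen of the butenolide becomes the C4 alkoxide. The closest known reaction types are the Parham-type cyclisation of an organolithium onto a lactone and the ring-closing acylation of the Hauser–Kraus annulation, which passes through the same kind of oxygen-bridged tetrahedral adduct, followed by a Weitz–Scheffer epoxidation with lithium tert-butyl peroxide. The carbocycle closes 6-exo-trig at the C1 carbonyl (5-exo-trig if counted through the bridging oxygen), and the oxirane closes 3-exo-tet at the peroxide oxygen when the C6 enolate displaces tert-butoxide. C4 is carried over unchanged from 20, and C5 and C6 are set by the C4 lithium alkoxide, which binds t-BuOOLi and delivers it to C5 on its own face, so the oxirane should form syn to the hydroxyl. The step needs exchange to outrun addition of t-BuLi to the lactone, which the low temperature and the prior N-lithiation secure, and it needs epoxidation at C5=C6 and not at C2=C3, which the electron-rich N-lithio enamide at C2 secures.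

**Part C – lower side chain**

Step 16
Reactants: 25 cyclopentane-1,3-dione
Product: 26 3-hydroxy-2-nitrocyclopent-2-en-1-one (enol form of 2-nitrocyclopentane-1,3-dione)
Conditions: fuming HNO3, Et2O, 0 °C
Reagents that add atoms: nitric acid, O[N+](=O)[O-]
Why: Electrophilic nitration of the enolic 1,3-dione takes place at its central carbon.

Step 17
Reactants: 26 3-hydroxy-2-nitrocyclopent-2-en-1-one
Product: 27 2-amino-3-hydroxycyclopent-2-en-1-one hydrochloride
Conditions: H2 (1 atm), Pd/C, MeOH, HCl, 25 °C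
Reagents that add atoms: hydrogen chloride, Cl
Why: Catalytic hydrogenation reduces the nitro group, and the amine is trapped as its hydrochloride to suppress self-condensation and air oxidation.

Step 18
Reactants: 28 ethyl (2E)-4-oxobut-2-enoate; 29 triiodomethane
Product: 30 ethyl (2E,4E)-5-iodopenta-2,4-dienoate
Conditions: CrCl2, THF, 0 °C
Reagents that add atoms: none
Why: Takai olefination (geminal dichromium reagent from triiodomethane and CrCl2) converts the aldehyde into the (E)-alkenyl iodide and leaves the (E)-enoate untouched.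

Step 19
Reactants: 30 ethyl (2E,4E)-5-iodopenta-2,4-dienoate
Product: 31 (2E,4E)-5-iodopenta-2,4-dienoic acid
Conditions: LiOH, THF/H2O, 25 °C; then aq HCl
Reagents that add atoms: lithium hydroxide, [Li+].[OH-]
Why: Saponification of the ester keeps the iododiene geometry.

Step 20
Reactants: 31 (2E,4E)-5-iodopenta-2,4-dienoic acid; 27 2-amino-3-hydroxycyclopent-2-en-1-one hydrochloride
Product: 32 (2E,4E)-N-(2-hydroxy-5-oxocyclopent-1-en-1-yl)-5-iodopenta-2,4-dienamide
Conditions: DCC, HOBt (cat.), N-methylmorpholine, DMF, 0 to 25 °C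
Reagents that add atoms: none
Why: Carbodiimide amide coupling acylates the nitrogen, and any enol ester formed at oxygen should transfer its acyl group to the neighbouring amine.

**Part D – union**

Step 21
Reactants: 24 (2E,4E)-5-cyclohexyl-N-[(1R,5R,6S)-5-ethenyl-5-hydroxy-2-oxo-7-oxabicyclo[4.1.0]hept-3-en-3-yl]penta-2,4-dienamide; 32 (2E,4E)-N-(2-hydroxy-5-oxocyclopent-1-en-1-yl)-5-iodopenta-2,4-dienamide
Product: 33 (2E,4E)-5-cyclohexyl-N-[(1R,5R,6S)-5-hydroxy-5-[(1E,3E,5E)-7-[(2-hydroxy-5-oxocyclopent-1-en-1-yl)amino]-7-oxohepta-1,3,5-trien-1-yl]-2-oxo-7-oxabicyclo[4.1.0]hept-3-en-3-yl]penta-2,4-dienamide (target)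
Conditions: Pd(OAc)2 (cat.), Ag2CO3, DMF, 25 °C, dark
Reagents that add atoms: none
Why: Heck reaction: oxidative addition of 32, insertion of the terminal vinyl group of 24 at its unsubstituted carbon, and syn β-hydride elimination (possible only away from the quaternary C4) should give the new (E)-alkene with retention of the iododiene geometry, with Ag2CO3 as halide scavenger under ligand-free conditions.

**Compound list**

1 | cyclohexanecarbaldehyde | O=CC1CCCCC1 | starting material
2 | ethyl (2E)-4-(diethoxyphosphoryl)but-2-enoate | CCOC(=O)/C=C/CP(=O)(OCC)OCC | starting material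
3 | ethyl (2E,4E)-5-cyclohexylpenta-2,4-dienoate | CCOC(=O)/C=C/C=C/C1CCCCC1 | intermediate
4 | (2E,4E)-5-cyclohexylpenta-2,4-dienoic acid | OC(=O)/C=C/C=C/C1CCCCC1 | intermediate
5 | methyl 2-{[(benzyloxy)carbonyl]amino}-2-(dimethoxyphosphoryl)acetate (racemic) | COC(=O)C(NC(=O)OCc1ccccc1)P(=O)(OC)OC | starting material
6 | methyl 2-amino-2-(dimethoxyphosphoryl)acetate (racemic) | COC(=O)C(N)P(=O)(OC)OC | intermediate
7 | methyl 2-[(2E,4E)-5-cyclohexylpenta-2,4-dienamido]-2-(dimethoxyphosphoryl)acetate (racemic) | COC(=O)C(NC(=O)/C=C/C=C/C1CCCCC1)P(=O)(OC)OC | intermediate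
8 | 4-{[tert-butyl(dimethyl)silyl]oxy}but-2-yn-1-ol | OCC#CCO[Si](C)(C)C(C)(C)C | starting material
9 | (2Z)-4-{[tert-butyl(dimethyl)silyl]oxy}-3-iodobut-2-en-1-ol | OC/C=C(\I)CO[Si](C)(C)C(C)(C)C | intermediate
10 | ethynyl(trimethyl)silane | C#C[Si](C)(C)C | starting material
11 | (2E)-3-({[tert-butyl(dimethyl)silyl]oxy}methyl)-5-(trimethylsilyl)pent-2-en-4-yn-1-ol | OC/C=C(\C#C[Si](C)(C)C)CO[Si](C)(C)C(C)(C)C | intermediate
12 | (2E)-3-({[tert-butyl(dimethyl)silyl]oxy}methyl)-5-iodopent-2-en-4-yn-1-ol | OC/C=C(\C#CI)CO[Si](C)(C)C(C)(C)C | intermediate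
13 | (2E,4Z)-3-({[tert-butyl(dimethyl)silyl]oxy}methyl)-5-iodopenta-2,4-dien-1-ol | OC/C=C(CO[Si](C)(C)C(C)(C)C)\C=C/I | intermediate
14 | [(2S,3S)-3-({[tert-butyl(dimethyl)silyl]oxy}methyl)-3-[(Z)-2-iodoethenyl]oxiran-2-yl]methanol | OC[C@@H]1O[C@]1(CO[Si](C)(C)C(C)(C)C)/C=C\I | intermediate
15 | tert-butyl{[(2S,3R)-3-(iodomethyl)-2-[(Z)-2-iodoethenyl]oxiran-2-yl]methoxy}dimethylsilane | IC[C@@H]1O[C@]1(CO[Si](C)(C)C(C)(C)C)/C=C\I | intermediate
16 | (1Z,3S)-3-({[tert-butyl(dimethyl)silyl]oxy}methyl)-1-iodopenta-1,4-dien-3-ol | CC(C)(C)[Si](C)(C)OC[C@](O)(C=C)/C=C\I | intermediate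
17 | (2S,3Z)-2-ethenyl-4-iodobut-3-ene-1,2-diol | OC[C@](O)(C=C)/C=C\I | intermediate
18 | (2S,3Z)-2-ethenyl-2-hydroxy-4-iodobut-3-enal | O=C[C@](O)(C=C)/C=C\I | intermediate
19 | methyl (4R,5Z)-2-[(2E,4E)-5-cyclohexylpenta-2,4-dienamido]-4-ethenyl-4-hydroxy-6-iodohexa-2,5-dienoate (mixture of C2=C3 isomers) | COC(=O)C(NC(=O)/C=C/C=C/C1CCCCC1)=C[C@](O)(C=C)/C=C\I | intermediate
20 | (2E,4E)-5-cyclohexyl-N-{(5R)-5-ethenyl-5-[(Z)-2-iodoethenyl]-2-oxo-2,5-dihydrofuran-3-yl}penta-2,4-dienamide | O=C1O[C@@](C=C)(/C=C\I)C=C1NC(=O)/C=C/C=C/C1CCCCC1 | intermediate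
21 | N-lithio amide of 20 in which lithium has replaced iodine on the (Z)-ethenyl arm | [Li]/C=C\[C@]1(C=C)OC(=O)C(=C1)N([Li])C(=O)/C=C/C=C/C1CCCCC1 | intermediate
22 | dilithium salt of the 4-ethenyl-7-oxabicyclo[2.2.1]hepta-2,5-dien-1-olate adduct bearing the amidate on C2 | [Li+].[Li+].[O-][C@@]12O[C@@](C=C)(C=C1)C=C2[N-]C(=O)/C=C/C=C/C1CCCCC1 | intermediate
23 | dilithium salt (alkoxide and amidate) of (2E,4E)-5-cyclohexyl-N-[(3S)-3-ethenyl-3-hydroxy-6-oxocyclohexa-1,4-dien-1-yl]penta-2,4-dienamide | [Li+].[Li+].O=C(/C=C/C=C/C1CCCCC1)[N-]C1=C[C@]([O-])(C=C)C=CC1=O | intermediate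
24 | (2E,4E)-5-cyclohexyl-N-[(1R,5R,6S)-5-ethenyl-5-hydroxy-2-oxo-7-oxabicyclo[4.1.0]hept-3-en-3-yl]penta-2,4-dienamide | O=C(/C=C/C=C/C1CCCCC1)NC1=C[C@](O)(C=C)[C@H]2O[C@H]2C1=O | intermediate
25 | cyclopentane-1,3-dione | O=C1CCC(=O)C1 | starting material
26 | 3-hydroxy-2-nitrocyclopent-2-en-1-one | O=C1CCC(O)=C1[N+](=O)[O-] | intermediate
27 | 2-amino-3-hydroxycyclopent-2-en-1-one hydrochloride | Cl.NC1=C(O)CCC1=O | intermediate
28 | ethyl (2E)-4-oxobut-2-enoate | CCOC(=O)/C=C/C=O | starting material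
29 | triiodomethane | IC(I)I | starting material
30 | ethyl (2E,4E)-5-iodopenta-2,4-dienoate | CCOC(=O)/C=C/C=C/I | intermediate
31 | (2E,4E)-5-iodopenta-2,4-dienoic acid | OC(=O)/C=C/C=C/I | intermediate
32 | (2E,4E)-N-(2-hydroxy-5-oxocyclopent-1-en-1-yl)-5-iodopenta-2,4-dienamide | O=C(/C=C/C=C/I)NC1=C(O)CCC1=O | intermediate
33 | (2E,4E)-5-cyclohexyl-N-[(1R,5R,6S)-5-hydroxy-5-[(1E,3E,5E)-7-[(2-hydroxy-5-oxocyclopent-1-en-1-yl)amino]-7-oxohepta-1,3,5-trien-1-yl]-2-oxo-7-oxabicyclo[4.1.0]hept-3-en-3-yl]penta-2,4-dienamide | O=C(/C=C/C=C/C1CCCCC1)NC1=C[C@](O)(/C=C/C=C/C=C/C(=O)NC2=C(O)CCC2=O)[C@H]2O[C@H]2C1=O | target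

**Step count and risks**

Total step count: 21. Longest linear sequence: 12 steps (steps 5 to 15 and step 21, from 8).

Most likely to fail, step 15 (key step). The alkenyllithium may be quenched or may react between molecules before C6 reaches C1 across the strained oxygen-bridged adduct, or t-BuLi may add to the lactone faster than it exchanges. The fallback sets out from 20 and comes back at 24. Reduction of the lactone with i-Bu2AlH (CH2Cl2, −78 °C) should give the 2-hydroxy-2,5-dihydrofuran (lactol) F1. Its open hydroxy-enal form then undergoes an intramolecular Nozaki–Hiyama–Kishi reaction (CrCl2, NiCl2 cat., DMSO, 25 °C), which forms the same C1–C6 bond under non-basic conditions and gives the cyclohexa-2,5-diene-1,4-diol F2 as a mixture of C1 epimers. MnO2 (CH2Cl2, 25 °C) oxidises the secondary bis-allylic alcohol to the neutral p-quinol F3, and t-BuOOLi (from t-BuOOH and n-BuLi, THF, −20 °C) epoxidises it syn to the hydroxyl to give 24.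

Second, step 14. Equilibration of the C2=C3 isomers may be incomplete, so that the ester that cannot lactonise accumulates, or base may trigger an α-ketol rearrangement of 18 before olefination. The fallback sets out from 16 and 7 and comes back at 20. Saponification of 7 (LiOH, THF/H2O) gives the phosphonoglycine acid F4. Yamaguchi esterification of the tertiary hydroxyl of 16 with F4 (2,4,6-trichlorobenzoyl chloride, Et3N, DMAP, toluene) gives the phosphonate ester F5. Desilylation (HF·pyridine, THF, 0 °C) gives the primary alcohol F6, and Dess–Martin oxidation gives the aldehyde F7. F7 closes by intramolecular Horner–Wadsworth–Emmons reaction (LiCl, i-Pr2NEt, MeCN), in which the ester tether enforces the cis geometry, to 20.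

Third, step 21. Insertion may occur at other alkenes of 24, or the epoxy ketone may open under palladium and silver. The fallback sets out from 24 and comes back at 33. Cross-metathesis of the vinyl group with 2-ethenyl-4,4,5,5-tetramethyl-1,3,2-dioxaborolane (second-generation Hoveyda–Grubbs catalyst, RuCl2(H2IMes)(=CH–C6H4–2-Oi-Pr), CH2Cl2, 40 °C) should give the (E)-alkenylboronate F8. Suzuki–Miyaura coupling of F8 with 32 (PdCl2(dppf), K3PO4, THF/H2O, 25 °C) then gives 33.

Further compounds
F1 | step 15 | (2E,4E)-5-cyclohexyl-N-{(5R)-5-ethenyl-2-hydroxy-5-[(Z)-2-iodoethenyl]-2,5-dihydrofuran-3-yl}penta-2,4-dienamide (both anomers) | OC1O[C@@](C=C)(/C=C\I)C=C1NC(=O)/C=C/C=C/C1CCCCC1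
F2 | step 15 | (2E,4E)-5-cyclohexyl-N-[(3S)-3-ethenyl-3,6-dihydroxycyclohexa-1,4-dien-1-yl]penta-2,4-dienamide (both C6 epimers) | O=C(/C=C/C=C/C1CCCCC1)NC1=C[C@](O)(C=C)C=CC1O
F3 | step 15 | (2E,4E)-5-cyclohexyl-N-[(3S)-3-ethenyl-3-hydroxy-6-oxocyclohexa-1,4-dien-1-yl]penta-2,4-dienamide | O=C(/C=C/C=C/C1CCCCC1)NC1=C[C@](O)(C=C)C=CC1=O
F4 | step 14 | 2-[(2E,4E)-5-cyclohexylpenta-2,4-dienamido]-2-(dimethoxyphosphoryl)acetic acid (racemic) | OC(=O)C(NC(=O)/C=C/C=C/C1CCCCC1)P(=O)(OC)OC
F5 | step 14 | (1Z,3S)-3-({[tert-butyl(dimethyl)silyl]oxy}methyl)-1-iodopenta-1,4-dien-3-yl 2-[(2E,4E)-5-cyclohexylpenta-2,4-dienamido]-2-(dimethoxyphosphoryl)acetate (both epimers at the phosphonate carbon) | CC(C)(C)[Si](C)(C)OC[C@](OC(=O)C(NC(=O)/C=C/C=C/C1CCCCC1)P(=O)(OC)OC)(C=C)/C=C\I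
F6 | step 14 | (1Z,3S)-3-(hydroxymethyl)-1-iodopenta-1,4-dien-3-yl 2-[(2E,4E)-5-cyclohexylpenta-2,4-dienamido]-2-(dimethoxyphosphoryl)acetate | OC[C@](OC(=O)C(NC(=O)/C=C/C=C/C1CCCCC1)P(=O)(OC)OC)(C=C)/C=C\I
F7 | step 14 | (1Z,3S)-3-formyl-1-iodopenta-1,4-dien-3-yl 2-[(2E,4E)-5-cyclohexylpenta-2,4-dienamido]-2-(dimethoxyphosphoryl)acetate | O=C[C@](OC(=O)C(NC(=O)/C=C/C=C/C1CCCCC1)P(=O)(OC)OC)(C=C)/C=C\I
F8 | step 21 | (2E,4E)-5-cyclohexyl-N-{(1R,5R,6S)-5-hydroxy-2-oxo-5-[(E)-2-(4,4,5,5-tetramethyl-1,3,2-dioxaborolan-2-yl)ethenyl]-7-oxabicyclo[4.1.0]hept-3-en-3-yl}penta-2,4-dienamide | O=C(/C=C/C=C/C1CCCCC1)NC1=C[C@](O)(/C=C/B2OC(C)(C)C(C)(C)O2)[C@H]2O[C@H]2C1=O
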